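Take the closed, stirred vessel of the north recipe, which is the south-east charge carried on to 170 min, and read the earlier runs before reckoning anything.

| flask | substrate | partner | target | time |
|---|---|---|---|---|
| south-east | 80.0 mM | 120 mM |  |  |
| south-west | 120 mM | 120 mM |  |  |
| west | 80.0 mM | 120 mM | 24.0 mM |  |
| north | 80.0 mM | 120 mM |  | 170 min |

| run | time / min | [target] / mM |
|---|---|---|
| south-east run | 2.7 | 3.90 |
| south-east run | 6.1 | 8.96 |
| south-east run | 14 | 17.80 |
| south-east run | 30 | 30.13 |
| south-east run | 68 | 40.43 |
| south-west run | 2.7 | 5.32 |
| south-west run | 6.1 | 12.31 |
| south-west run | 14 | 25.25 |
| south-west run | 30 | 42.59 |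
| south-west run | 68 | 59.17 |
| west run | 2.7 | 27.12 |
| west run | 6.1 | 31.58 |
| west run | 14 | 38.67 |
| west run | 30 | 47.99 |
| west run | 68 | 54.75 |

(scatter of a reading: 0.2 mM)

* reaction order in [substrate] at the outset, round the charge of the south-east run, defined at two percent of the substrate turned into target (one fixed amount of target, the same in the runs compared)
* target in the north run at 170 min, as a share of the substrate charged

- Overall: substrate + partner -> target.
- Constant volume, constant temperature.
- A reading of a species includes what of it is bound.
- "The second partner" is partner.
- An order is taken over about fifteen percent of the charge, up and down.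

Ask first how steeply the early rate follows [substrate]. Divide the first south-west reading by the first south-east reading, 1.36 for a charge ratio of 1.50, and take from the logarithms an order near 0.766, which is less than first order.

Ask next what charged target does at equal substrate. The first west gain runs at 1.16 mM min⁻¹ against 1.44 mM min⁻¹ in the south-east run, slower, so spread that gap over the 24.0 mM charged and call the result the target drain, the net rate given up per mM of [target] present, 0.0120 min⁻¹, a pseudo-first-order reading.

Ask last where the south-east run stands at 68 min. The drain was read with [partner] near its charge, and by 68 min in the south-east run at most 79.6 mM of partner remains, a share of 0.663 of the charge, so, on my own assumption that the drain follows [partner] in proportion, scale it by that share: on 40.43 mM it comes to about 0.323 mM min⁻¹, beside a net rise of 0.271 mM min⁻¹ over the last interval, while at most 39.6 mM of substrate remains, about half of the charge. Expect [target] to top out soon after, and commit to about that reading, 50.5% of the charge.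

The forecast gives 0.78 and 54.5%, judging that “this looks mainly like catalyst dying”, and so stands 4 percentage points above my figure.

The north flask gives 0.86 and 49.3%, which is 39.4 mM of target at 170 min, less than the 40.43 mM read at 68 min from the same charge.

    substrate + partner ⇌ intermediate (12.90 M⁻¹ min⁻¹, 1.692 min⁻¹)
    intermediate → target (0.06720 min⁻¹)
    target + partner → side product (0.1722 M⁻¹ min⁻¹)
    2 partner ⇌ idle reagent dimer, settled at all times (4.280 M⁻¹)

Put the drain to use once more on the west run: divided by the 0.172 M⁻¹ min⁻¹ of target + partner → side product, it reads a [partner] of 69.8 mM against a charge of 120 mM.

Readings and results are simulated for substances that don't exist; scatter was added.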